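A direct plan would build the flavonol from the ring B side. The α‑alkoxy aryl ketone A1, 1‑[3‑(benzyloxy)‑4‑(methoxymethoxy)phenyl]‑2‑(methoxymethoxy)ethan‑1‑one, would be C‑acylated as its enolate with 2,4,6‑trifluorobenzoyl chloride, and ring C would close by displacement of an ortho fluoride (O1–C8a) to give the 5,7‑difluoroflavone A2.
Both fluorides would then be exchanged for benzyloxy groups (A3), the two MOM ethers cleaved, the 3‑ and 4'‑hydroxyls sulfated and the benzyl ethers hydrogenolysed.
Weak point 1: the run‑up to A1 would take five linear steps (bromination, two MOM protections, a Weinreb amide, an aryllithium addition) for an acyclic ketone that holds no ring of the core beyond a bought arene.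
Weak point 2: the exchange of fluoride for benzyloxy would build nothing. It needs two SNAr steps on a ring that the first alkoxy group deactivates, run with alkoxide in hot DMSO on a base‑sensitive 4‑pyranone, only to install oxygens that a phloroglucinol ring has from the start.
Weak point 3: the MOM cleavage would have to spare the 5‑O‑benzyl group peri to the carbonyl, the most acid‑labile ether of A3, so a late protecting‑group step would fight its own selectivity.

**Retrosynthetic overview**
Ring A carries its two bonds to ring C, C4a–C4 and C8a–O1, on neighbouring carbons with the 5‑oxygen beside C4a; cutting both at once turns ring A into 3,5‑bis(benzyloxy)benzyne, made from a symmetric phenol.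
The partner would be a 3‑arylpropiolic acid that already holds ring B, C2, C3, C4 and O1; the aryne would insert into its C(acyl)–O bond, steered by the benzyloxy group beside the triple bond, and O1–C2 would then close ring C (6‑endo‑dig), the only ring formed.
The 3‑hydroxyl would be introduced free by epoxidation of C2=C3; the same acid treatment would remove the 4'‑MOM group and the peri 5‑O‑benzyl group, which is intended, because the chelated 5‑OH does not take up SO3.
No fluorine placeholders, no glycolate chain and no MOM cleavage that must spare a labile benzyl ether are needed; each fragment is three steps from a bought phenol.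

Key step: step 7

Assumption: the sulfate monoesters are written as free acids; they would be handled as dipotassium salts, and the free acid of the target would be set free only at the end by cold cation exchange.

**Route**

Step 1
Reactants: 1 3,5‑bis(benzyloxy)phenol
Product: 2 3,5‑bis(benzyloxy)phenyl N‑isopropylcarbamate
Conditions: i‑PrNCO (1.3 equiv), Et3N (0.2 equiv), CH2Cl2, rt
Reagents that add atoms: isopropyl isocyanate, CC(C)N=C=O
Why: Base‑catalysed addition of the phenol to the isocyanate (carbamoylation) gives the O‑aryl carbamate that serves as directing group for step 2 and as a masked phenol.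

Step 2
Reactants: 2 3,5‑bis(benzyloxy)phenyl N‑isopropylcarbamate
Product: 6 3,5‑bis(benzyloxy)‑2‑(trimethylsilyl)phenyl N‑isopropylcarbamate, via N‑silyl carbamate 3 (not isolated), via ortho‑lithiated carbamate 4 (not isolated), via N‑silyl ortho‑silyl carbamate 5 (not isolated)
Conditions: TBSOTf (1.1 equiv), TMEDA (1.1 equiv), Et2O–THF, 0 °C → rt; then TMEDA (2 equiv), n‑BuLi (2.1 equiv), −78 °C; TMSCl (3 equiv), −78 °C → rt; aq. NaHSO4
Reagents that add atoms: chlorotrimethylsilane, C[Si](C)(C)Cl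
Why: Directed ortho‑metalation, in which the N‑silylated carbamate sends n‑BuLi/TMEDA to C2 (equivalent to C6 by symmetry), the position flanked by the carbamate and a benzyloxy oxygen, and TMSCl traps the aryllithium at −78 °C before an anionic Fries shift; the N‑silyl group is lost on acidic work‑up.

Step 3
Reactants: 6 3,5‑bis(benzyloxy)‑2‑(trimethylsilyl)phenyl N‑isopropylcarbamate
Product: 8 3,5‑bis(benzyloxy)‑2‑(trimethylsilyl)phenyl trifluoromethanesulfonate, via ortho‑silyl phenol 7 (not isolated)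
Conditions: DBU (1.5 equiv), Et2NH (1.2 equiv), MeCN, 40 °C; then PhNTf2 (1.5 equiv), rt
Reagents that add atoms: N‑phenylbis(trifluoromethanesulfonimide), O=S(=O)(N(c1ccccc1)S(=O)(=O)C(F)(F)F)C(F)(F)F
Why: Base‑induced cleavage of the N–H carbamate through the isocyanate (E1cB), trapped by Et2NH as the urea, frees the phenoxide, which is triflated in the same flask to give the ortho‑silylaryl triflate that serves as aryne precursor.

Step 4
Reactants: 9 2‑(benzyloxy)phenol
Product: 10 2‑(benzyloxy)‑4‑iodophenol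
Conditions: NIS (1.05 equiv), TFA (0.1 equiv), MeCN, 0 °C → rt
Reagents that add atoms: N‑iodosuccinimide, O=C1CCC(=O)N1I
Why: Electrophilic aromatic iodination, in which the free hydroxyl outranks the benzyloxy group as activator and sends iodine to its unhindered para position.

Step 5
Reactants: 10 2‑(benzyloxy)‑4‑iodophenol
Product: 11 2‑(benzyloxy)‑4‑iodo‑1‑(methoxymethoxy)benzene
Conditions: MOMCl (1.5 equiv), i‑Pr2NEt (2 equiv), CH2Cl2, 0 °C → rt
Reagents that add atoms: chloromethyl methyl ether, COCCl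
Why: O‑Alkylation of the phenol by the α‑chloro ether under amine base (MOM protection), needed because a free phenoxide would add to the aryne in step 7.

Step 6
Reactants: 11 2‑(benzyloxy)‑4‑iodo‑1‑(methoxymethoxy)benzene; 12 propiolic acid
Product: 13 3‑[3‑(benzyloxy)‑4‑(methoxymethoxy)phenyl]prop‑2‑ynoic acid
Conditions: 12 (1.5 equiv), Pd(PPh3)4 (zerovalent palladium, 3 mol %), DBU (3 equiv), DMSO, 35 °C; cold aq. citric acid to pH 4
Reagents that add atoms: none
Why: Copper‑free Sonogashira‑type coupling of the aryl iodide with propiolic acid as its DBU salt, run near room temperature so that the arylpropiolic acid does not decarboxylate and couple a second time.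

Step 7
Reactants: 8 3,5‑bis(benzyloxy)‑2‑(trimethylsilyl)phenyl trifluoromethanesulfonate; 13 3‑[3‑(benzyloxy)‑4‑(methoxymethoxy)phenyl]prop‑2‑ynoic acid
Product: 16 5,7‑bis(benzyloxy)‑2‑[3‑(benzyloxy)‑4‑(methoxymethoxy)phenyl]‑4H‑chromen‑4‑one, via 3,5‑bis(benzyloxy)benzyne 14 (not isolated), via hydroxyaryl ynone 15 (not isolated)
Conditions: 8 (1.5 equiv), CsF (4 equiv), THF, 125 °C, sealed tube
Reagents that add atoms: none
Why: Fluoride attacks silicon of 8 and triflate leaves to give aryne 14; the cesium carboxylate of 13 adds through oxygen, the aryl anion so formed attacks the neighbouring ester carbonyl through a four‑membered transition state and the C(acyl)–O bond breaks, a net insertion of the aryne into that bond that gives the 2‑acylphenoxide 15, whose oxygen then adds to the ynone β‑carbon before protonation at C3 gives flavone 16. The closest known reaction type is the intermolecular C–O addition of carboxylic acids to arynes with cyclisation in the same flask, which turns cinnamic acids into flavanones and arylpropiolic acids into flavones. Ring C closes by 6‑endo‑dig conjugate addition of O1 to C2. No stereocentre is formed. The step needs one regiochemistry of aryne addition, and the benzyloxy group beside the triple bond secures it: the oxygen nucleophile goes to the distal aryne carbon (the later C8a) because the negative charge then develops on the carbon next to the inductively withdrawing C–O bond (the later C4a), so the acyl group lands between the new oxygen and that benzyloxy group and the 5,7‑pattern follows. It also needs 6‑endo over 5‑exo closure, which the polarisation of the ynone by the C4 carbonyl favours under aprotic fluoride conditions.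

Step 8
Reactants: 16 5,7‑bis(benzyloxy)‑2‑[3‑(benzyloxy)‑4‑(methoxymethoxy)phenyl]‑4H‑chromen‑4‑one
Product: 19 7‑(benzyloxy)‑2‑[3‑(benzyloxy)‑4‑hydroxyphenyl]‑3,5‑dihydroxy‑4H‑chromen‑4‑one (7,3'‑di‑O‑benzylquercetin), via flavone 2,3‑epoxide 17 (not isolated), via 3‑hydroxyflavone 18 (not isolated)
Conditions: DMDO (0.08 M in acetone, 3 equiv), CH2Cl2, 0 °C → rt; evaporate; then conc. HCl–AcOH (1:10), 60 °C
Reagents that add atoms: dimethyldioxirane, CC1(C)OO1
Why: Epoxidation of the enol‑ether double bond C2=C3 by the dioxirane and acid‑induced opening of the 2,3‑epoxide to the 3‑hydroxyflavone (the two stereocentres of racemic 17 are lost again); the same acid hydrolyses the MOM acetal and cleaves the benzyl ether peri to the chelating C4 carbonyl, while the 7‑ and 3'‑benzyl ethers, which lack this assistance, should stay.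

Step 9
Reactants: 19 7‑(benzyloxy)‑2‑[3‑(benzyloxy)‑4‑hydroxyphenyl]‑3,5‑dihydroxy‑4H‑chromen‑4‑one
Product: 20 7‑(benzyloxy)‑2‑[3‑(benzyloxy)‑4‑(sulfooxy)phenyl]‑5‑hydroxy‑4‑oxo‑4H‑chromen‑3‑yl hydrogen sulfate
Conditions: SO3·pyridine (6 equiv), pyridine, rt → 40 °C; cold dilute aq. KOH to pH 8 (dipotassium salt); reversed‑phase chromatography
Reagents that add atoms: sulfur trioxide–pyridine complex, O=S(=O)([O-])[n+]1ccccc1
Why: O‑Sulfation by SO3 transfer from its pyridine complex at the enolic 3‑OH and the phenolic 4'‑OH, while the 5‑OH, locked in a hydrogen bond to the C4 carbonyl, is not expected to react under these conditions (flavonol sulfation is known to leave it free) and the 7‑ and 3'‑oxygens are benzylated.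

Step 10
Reactants: 20 7‑(benzyloxy)‑2‑[3‑(benzyloxy)‑4‑(sulfooxy)phenyl]‑5‑hydroxy‑4‑oxo‑4H‑chromen‑3‑yl hydrogen sulfate
Product: 21 quercetin 3,4'‑bissulfate
Conditions: H2 (1 atm), 10% Pd/C, MeOH–H2O, rt, on the dipotassium salt; cold H+ cation‑exchange resin, freeze‑drying
Reagents that add atoms: none
Why: Catalytic hydrogenolysis of the two aryl benzyl ethers over Pd/C at one atmosphere, under which sulfate monoester salts and the tetrasubstituted C2=C3 bond should stay intact; cold cation exchange then gives the free acid.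

**Compound list**

1 | 3,5‑bis(benzyloxy)phenol | Oc1cc(OCc2ccccc2)cc(OCc2ccccc2)c1 | starting material
2 | 3,5‑bis(benzyloxy)phenyl N‑isopropylcarbamate | CC(C)NC(=O)Oc1cc(OCc2ccccc2)cc(OCc2ccccc2)c1 | intermediate
3 | 3,5‑bis(benzyloxy)phenyl N‑(tert‑butyldimethylsilyl)‑N‑isopropylcarbamate | CC(C)N(C(=O)Oc1cc(OCc2ccccc2)cc(OCc2ccccc2)c1)[Si](C)(C)C(C)(C)C | intermediate (not isolated)
4 | {2,4‑bis(benzyloxy)‑6‑[(N‑(tert‑butyldimethylsilyl)‑N‑isopropylcarbamoyl)oxy]phenyl}lithium | [Li]c1c(OC(=O)N(C(C)C)[Si](C)(C)C(C)(C)C)cc(OCc2ccccc2)cc1OCc1ccccc1 | intermediate (not isolated)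
5 | 3,5‑bis(benzyloxy)‑2‑(trimethylsilyl)phenyl N‑(tert‑butyldimethylsilyl)‑N‑isopropylcarbamate | CC(C)N(C(=O)Oc1cc(OCc2ccccc2)cc(OCc2ccccc2)c1[Si](C)(C)C)[Si](C)(C)C(C)(C)C | intermediate (not isolated)
6 | 3,5‑bis(benzyloxy)‑2‑(trimethylsilyl)phenyl N‑isopropylcarbamate | CC(C)NC(=O)Oc1cc(OCc2ccccc2)cc(OCc2ccccc2)c1[Si](C)(C)C | intermediate
7 | 3,5‑bis(benzyloxy)‑2‑(trimethylsilyl)phenol (present as its amidinium phenoxide) | Oc1cc(OCc2ccccc2)cc(OCc2ccccc2)c1[Si](C)(C)C | intermediate (not isolated)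
8 | 3,5‑bis(benzyloxy)‑2‑(trimethylsilyl)phenyl trifluoromethanesulfonate | C[Si](C)(C)c1c(OS(=O)(=O)C(F)(F)F)cc(OCc2ccccc2)cc1OCc1ccccc1 | intermediate
9 | 2‑(benzyloxy)phenol | Oc1ccccc1OCc1ccccc1 | starting material
10 | 2‑(benzyloxy)‑4‑iodophenol | Oc1ccc(I)cc1OCc1ccccc1 | intermediate
11 | 2‑(benzyloxy)‑4‑iodo‑1‑(methoxymethoxy)benzene | COCOc1ccc(I)cc1OCc1ccccc1 | intermediate
12 | propiolic acid (prop‑2‑ynoic acid) | C#CC(=O)O | starting material
13 | 3‑[3‑(benzyloxy)‑4‑(methoxymethoxy)phenyl]prop‑2‑ynoic acid | COCOc1ccc(C#CC(=O)O)cc1OCc1ccccc1 | intermediate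
14 | 3,5‑bis(benzyloxy)benzyne (1,2‑didehydro‑3,5‑bis(benzyloxy)benzene) | C1#CC(OCc2ccccc2)=CC(OCc2ccccc2)=C1 | intermediate (not isolated)
15 | 1‑[2,4‑bis(benzyloxy)‑6‑hydroxyphenyl]‑3‑[3‑(benzyloxy)‑4‑(methoxymethoxy)phenyl]prop‑2‑yn‑1‑one (present as its cesium phenoxide) | O=C(C#Cc1ccc(OCOC)c(OCc2ccccc2)c1)c1c(O)cc(OCc2ccccc2)cc1OCc1ccccc1 | intermediate (not isolated)
16 | 5,7‑bis(benzyloxy)‑2‑[3‑(benzyloxy)‑4‑(methoxymethoxy)phenyl]‑4H‑chromen‑4‑one | O=c1cc(-c2ccc(OCOC)c(OCc3ccccc3)c2)oc2cc(OCc3ccccc3)cc(OCc3ccccc3)c12 | intermediate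
17 | 2,3‑epoxide of flavone 16: 5,7‑bis(benzyloxy)‑2‑[3‑(benzyloxy)‑4‑(methoxymethoxy)phenyl]‑2,3‑epoxy‑2,3‑dihydro‑4H‑chromen‑4‑one (racemic; oxirane cis‑fused) | O=C1c2c(OCc3ccccc3)cc(OCc3ccccc3)cc2OC2(c3ccc(OCOC)c(OCc4ccccc4)c3)OC12 | intermediate (not isolated)
18 | 5,7‑bis(benzyloxy)‑2‑[3‑(benzyloxy)‑4‑(methoxymethoxy)phenyl]‑3‑hydroxy‑4H‑chromen‑4‑one | O=c1c(O)c(-c2ccc(OCOC)c(OCc3ccccc3)c2)oc2cc(OCc3ccccc3)cc(OCc3ccccc3)c12 | intermediate (not isolated)
19 | 7‑(benzyloxy)‑2‑[3‑(benzyloxy)‑4‑hydroxyphenyl]‑3,5‑dihydroxy‑4H‑chromen‑4‑one (7,3'‑di‑O‑benzylquercetin) | O=c1c(O)c(-c2ccc(O)c(OCc3ccccc3)c2)oc2cc(OCc3ccccc3)cc(O)c12 | intermediate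
20 | 7‑(benzyloxy)‑2‑[3‑(benzyloxy)‑4‑(sulfooxy)phenyl]‑5‑hydroxy‑4‑oxo‑4H‑chromen‑3‑yl hydrogen sulfate | O=c1c(OS(=O)(=O)O)c(-c2ccc(OS(=O)(=O)O)c(OCc3ccccc3)c2)oc2cc(OCc3ccccc3)cc(O)c12 | intermediate
21 | quercetin 3,4'‑bissulfate (5,7‑dihydroxy‑2‑[3‑hydroxy‑4‑(sulfooxy)phenyl]‑4‑oxo‑4H‑chromen‑3‑yl hydrogen sulfate) | O=c1c(OS(=O)(=O)O)c(-c2ccc(OS(=O)(=O)O)c(O)c2)oc2cc(O)cc(O)c12 | target

**Step count and risks**

Total steps: 10. Longest linear sequence: 7 steps (1, 2, 3, 7, 8, 9, 10, or equally 4, 5, 6, 7, 8, 9, 10).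

Steps most likely to fail:

Step 7. The cesium arylpropiolate may decarboxylate at 125 °C before it meets the aryne, the aryne may oligomerise, or the phenoxide may close 5‑exo to the aurone. The fallback sets out from carbamate 2 and acid 13 and returns at flavone 16. Acid 13 would be coupled with MeNH(OMe)·HCl and a carbodiimide to the Weinreb amide 3‑[3‑(benzyloxy)‑4‑(methoxymethoxy)phenyl]‑N‑methoxy‑N‑methylprop‑2‑ynamide F1. The ortho‑lithiated carbamate 4, generated from 2 as in step 2, would be acylated with F1 at −78 °C to give, after work‑up, 3,5‑bis(benzyloxy)‑2‑{3‑[3‑(benzyloxy)‑4‑(methoxymethoxy)phenyl]prop‑2‑ynoyl}phenyl N‑isopropylcarbamate F2. Et2NH and DBU in MeCN at 40 °C would then unmask the phenol, which closes onto the ynone to give 16.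

Step 8. The epoxidation may be slow enough for the dioxirane to oxidise benzylic C–H bonds, and the hot protic acid may take a second benzyl ether or cause C‑benzylation of ring A. The fallback sets out from flavone 16 and returns at triol 19. Deprotonation at C3 with LiN(i‑Pr)2 at −78 °C, trapping with B(OMe)3 and oxidation with H2O2/AcOH (borylation–oxidation) would give 18, isolated this time. MgBr2·OEt2 in toluene–Et2O would then remove only the peri benzyl group through chelation between O4 and O5, giving 7‑(benzyloxy)‑2‑[3‑(benzyloxy)‑4‑(methoxymethoxy)phenyl]‑3,5‑dihydroxy‑4H‑chromen‑4‑one F3. Dilute HCl in MeOH at 40 °C would cleave the MOM ether to 19.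

Step 2. n‑BuLi/TMEDA may deprotonate a benzylic CH2 (followed by Wittig rearrangement), or the lithiated carbamate may undergo the anionic Fries shift before silylation. The fallback sets out from phenol 1 and returns at triflate 8, bypassing steps 1 to 3. Amine‑catalysed ortho‑bromination (NBS, catalytic i‑Pr2NH, CH2Cl2, −78 → 0 °C) would give 3,5‑bis(benzyloxy)‑2‑bromophenol F4. O‑Silylation with (Me3Si)2NH would give [3,5‑bis(benzyloxy)‑2‑bromophenoxy]trimethylsilane F5. n‑BuLi at −100 °C would then effect bromine–lithium exchange, faster than benzylic deprotonation, and the 1,3‑shift of silicon from oxygen to carbon (retro‑Brook); Tf2O would trap the phenoxide as 8.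

**Further compounds**

F1 | step 7 | 3‑[3‑(benzyloxy)‑4‑(methoxymethoxy)phenyl]‑N‑methoxy‑N‑methylprop‑2‑ynamide | CON(C)C(=O)C#Cc1ccc(OCOC)c(OCc2ccccc2)c1
F2 | step 7 | 3,5‑bis(benzyloxy)‑2‑{3‑[3‑(benzyloxy)‑4‑(methoxymethoxy)phenyl]prop‑2‑ynoyl}phenyl N‑isopropylcarbamate | CC(C)NC(=O)Oc1cc(OCc2ccccc2)cc(OCc2ccccc2)c1C(=O)C#Cc1ccc(OCOC)c(OCc2ccccc2)c1
F3 | step 8 | 7‑(benzyloxy)‑2‑[3‑(benzyloxy)‑4‑(methoxymethoxy)phenyl]‑3,5‑dihydroxy‑4H‑chromen‑4‑one | O=c1c(O)c(-c2ccc(OCOC)c(OCc3ccccc3)c2)oc2cc(OCc3ccccc3)cc(O)c12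
F4 | step 2 | 3,5‑bis(benzyloxy)‑2‑bromophenol | Oc1cc(OCc2ccccc2)cc(OCc2ccccc2)c1Br
F5 | step 2 | [3,5‑bis(benzyloxy)‑2‑bromophenoxy]trimethylsilane | C[Si](C)(C)Oc1cc(OCc2ccccc2)cc(OCc2ccccc2)c1Br
A1 | direct plan | 1‑[3‑(benzyloxy)‑4‑(methoxymethoxy)phenyl]‑2‑(methoxymethoxy)ethan‑1‑one | COCOCC(=O)c1ccc(OCOC)c(OCc2ccccc2)c1
A2 | direct plan | 2‑[3‑(benzyloxy)‑4‑(methoxymethoxy)phenyl]‑5,7‑difluoro‑3‑(methoxymethoxy)‑4H‑chromen‑4‑one | COCOc1c(-c2ccc(OCOC)c(OCc3ccccc3)c2)oc2cc(F)cc(F)c2c1=O
A3 | direct plan | 5,7‑bis(benzyloxy)‑2‑[3‑(benzyloxy)‑4‑(methoxymethoxy)phenyl]‑3‑(methoxymethoxy)‑4H‑chromen‑4‑one | COCOc1c(-c2ccc(OCOC)c(OCc3ccccc3)c2)oc2cc(OCc3ccccc3)cc(OCc3ccccc3)c2c1=O
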